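This flask is slow: 25.6% of its X still stands at 1.67 d. So the decision for the next flask, charged alike, is whether to leave it the full 8.0 d or stop it early.

| flask | X | E | remark | time |
|---|---|---|---|---|
| spring | 2 M | 2.2 M | the very flask that is asked about, followed so far |  |
| flask | 2.0 M | 2.20 M |  | 8.0 d |

- spring (time / d: G / %, X / %): 0.333: 10.2, 65.3; 0.500: 15.7, 56.0; 0.833: 23.9, 42.7; 1.67: 26.1, 25.6; 2.50: 22.4, 17.5; 4.00: 18.5, 11.0

(standard deviation of a reading: 0.5 percentage points)



- time up to 8.0 d at which G stands highest
- the amount of G, in percent of the X charged, at that time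

The decision hangs on how much X is still to react late. I take X, the limiting reagent, to react with E one to one at second order. The gap c_E − c_X between their concentrations then stays fixed, and the common logarithm lg(c_E/c_X) climbs in a straight line with time. The reading at 1.67 d gives w = 0.305 M⁻¹ d⁻¹, the decades gained per day per molar of gap. The reading at 4.00 d gives 0.299 M⁻¹ d⁻¹.

With w, lg(c_E/c_X) reaches 0.529 at 8.0 d, which leaves 4.20% of X. So I reckon that X loses 6.8 percentage points after 4.00 d. Added whole to the 18.5% of G read then, that makes 25.3%, less than the 26.1% read at 1.67 d, provided the unseen share gives no G back. That margin of 0.8 points stands against a scatter of 0.5 points per reading, so it is thin ground, but I take it and stop the next flask near the reading at 1.67 d.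

The forecast puts the highest G at 1.35 d (1.1 d to 1.65 d), with 26.8% (26% to 28%), and it says “Nothing suggests a later rise”. That peak is its figure, not mine.

The flask has G highest at 1.34 d, with 26.8%.

    X + E → L + D (k = 8.10 × 10⁻⁶ M⁻¹ s⁻¹)
    L → G (k = 2.60 × 10⁻⁵ s⁻¹)
    G ⇌ Q (K = 4.00, k = 1.40 × 10⁻⁵ s⁻¹)
    L → Z (k = 3.70 × 10⁻⁶ s⁻¹)

X and E make L and D from the start, and at 0.800 d the flask holds 18.6% of L, 22.9% of G and 10.4% of Q. By 4.00 d L has fallen to 1.52%, while G, turning to Q, stands at 18.4% against 58.3% of Q. At 8.00 d this flask holds 4.22% of X, and w gave 4.20%. In a neighbour flask charged with 0.80 M of X, w gives 0.0245% of that X left at 8.0 d, and the flask holds 0.025%.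

The readings were generated by integration for substances that don't exist, and the scatter is random.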